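**Assumption:** the target has no stereocentre (it is achiral), so the SMILES as given defines it completely and no stereocontrol is needed.

## Retrosynthetic overview

1. Target 5 comes from its bis(benzyl) ether 4 by O-debenzylation; the aromatic ring is bought intact and no ring is formed in the route.
2. Key disconnection of 4: the C1'–C2' bond (ArCH2–C=O), made between an acyl anion equivalent and a benzylic electrophile.
3. The acyl anion is not a masked aldehyde: it is the acyl tetracarbonylferrate 3, generated directly from the C22 acid chloride 1 with Na2Fe(CO)4.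
4. Starting materials: docosanoyl (behenoyl) chloride 1 and 3,5-bis(benzyloxy)benzyl bromide 2.

## Route

**Step 1**
Reactants: 1 docosanoyl chloride; 2 3,5-bis(benzyloxy)benzyl bromide
Product: 4 1-[3,5-bis(benzyloxy)phenyl]tricosan-2-one, via sodium docosanoyltetracarbonylferrate 3 (not isolated)
Conditions: Na2Fe(CO)4·1.5 dioxane (1.0 equiv), THF–NMP (4:1), 0 °C to rt, 1 h, Ar; then 2 (1.0 equiv), CO (1 atm), rt, 12 h; aq. NH4Cl work-up, effluent through a bleach scrubber
Reagents that add atoms: none
Why: Collman ketone synthesis: the supernucleophilic Fe(CO)4(2−) displaces chloride from 1 to give acylferrate 3, an unmasked acyl anion equivalent; 3 undergoes oxidative addition of the reactive benzylic bromide 2 at iron, and acyl–benzyl reductive elimination releases ketone 4 directly, with CO capturing the Fe(CO)4 fragment as Fe(CO)5. NMP loosens the Na+ ion pair and speeds the alkylation; benzyl ethers are inert.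

**Step 2**
Reactants: 4 1-[3,5-bis(benzyloxy)phenyl]tricosan-2-one
Product: 5 5-(2'-oxotricosyl)resorcinol [1-(3,5-dihydroxyphenyl)tricosan-2-one]
Conditions: H2 (1 atm), 10% Pd/C, EtOAc–THF (1:1), 30 °C
Reagents that add atoms: none
Why: Catalytic hydrogenolysis of the two benzylic C–O bonds of the aryl benzyl ethers; the saturated, non-conjugated ketone and the ArCH2–C(=O) bond are not reduced at 1 atm over Pd/C, and warm EtOAc–THF keeps the waxy substrate in solution.

## Compound list

1 | docosanoyl chloride (behenoyl chloride) | CCCCCCCCCCCCCCCCCCCCCC(=O)Cl | starting material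
2 | 3,5-bis(benzyloxy)benzyl bromide | BrCc1cc(OCc2ccccc2)cc(OCc2ccccc2)c1 | starting material
3 | sodium docosanoyltetracarbonylferrate(1−) | [Na+].CCCCCCCCCCCCCCCCCCCCCC(=O)[Fe-](=C=O)(=C=O)(=C=O)=C=O | intermediate
4 | 1-[3,5-bis(benzyloxy)phenyl]tricosan-2-one | CCCCCCCCCCCCCCCCCCCCCC(=O)Cc1cc(OCc2ccccc2)cc(OCc2ccccc2)c1 | intermediate
5 | 5-(2'-oxotricosyl)resorcinol | CCCCCCCCCCCCCCCCCCCCCC(=O)Cc1cc(O)cc(O)c1 | target

## Summary

Total step count: 2. Longest linear sequence: 2 steps.

The route has only two steps, so both are ranked and there is no third.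

**Most likely to fail: step 1.** Risks are incomplete formation of acylferrate 3, and benzylation of residual Fe(CO)4(2−) followed by CO insertion, which gives arylacetyl by-products. Fallback: replace the metal acyl anion by a sulfur-stabilised one. It sets out from 1, which is reduced with LiAlH(OtBu)3 in THF at −78 °C to docosanal F1. F1 is condensed with propane-1,3-dithiol (BF3·OEt2, CH2Cl2) to give 2-henicosyl-1,3-dithiane F2. F2 is lithiated with n-BuLi in THF at −30 °C and alkylated with 2 to give 2-[3,5-bis(benzyloxy)benzyl]-2-henicosyl-1,3-dithiane F3. F3 is unmasked with MeI/CaCO3 in aqueous MeCN at 60 °C, and the fallback comes back to the route at 4.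

**Second: step 2.** Risks are slow or incomplete debenzylation of the poorly soluble substrate, and partial reduction of the ketone if the reaction is forced. Fallback: change the phenol protecting group so that no hydrogenation is needed. It sets out from 1, converted to 3 exactly as in step 1. Then 3 is alkylated with 3,5-dimethoxybenzyl bromide F4 in place of 2, to give 1-(3,5-dimethoxyphenyl)tricosan-2-one F5. F5 is demethylated with BBr3 in CH2Cl2 (−78 °C to rt) followed by aqueous work-up, and the fallback comes back to the route at 5.

## Further compounds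

F1 | step 1 | docosanal | CCCCCCCCCCCCCCCCCCCCCC=O
F2 | step 1 | 2-henicosyl-1,3-dithiane | CCCCCCCCCCCCCCCCCCCCCC1SCCCS1
F3 | step 1 | 2-[3,5-bis(benzyloxy)benzyl]-2-henicosyl-1,3-dithiane | CCCCCCCCCCCCCCCCCCCCCC1(Cc2cc(OCc3ccccc3)cc(OCc3ccccc3)c2)SCCCS1
F4 | step 2 | 3,5-dimethoxybenzyl bromide | COc1cc(CBr)cc(OC)c1
F5 | step 2 | 1-(3,5-dimethoxyphenyl)tricosan-2-one | CCCCCCCCCCCCCCCCCCCCCC(=O)Cc1cc(OC)cc(OC)c1
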